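Labels: ring A is the catechol ring, ring B the furan, ring C the central carbocycle (dibenzofuran locants C1 to C4, C4a, C9b), ring D the lactone, and Cα the ring D carbon that carries the 4-hydroxyphenyl group.
Enabling feature: Cα joins three pieces that can be obtained separately (C1 of ring C, the para carbon of a phenol, the lactone carbonyl). C1 is the single unsubstituted carbon of ring C, ortho to the oxygen on C2 and para to the oxygen on C4.
Cuts, in order: the catechol is masked as its dimethyl ether. The C4=O/C1=Cα quinone methide is reduced to a leuco lactone. C1-Cα, Cα-aryl and O(C2)-C(=O) are cut together to a dibenzofuran-2,4-diol, glyoxylic acid and phenol. Ring B is then cut at C9a-C9b and at C4a-O, and last the C3-phenyl bond.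
Forward: ring C (2-bromoresorcinol) is phenylated and iodinated, then tied to ring A by an Ullmann ether bond. Ring B closes by direct arylation and ring D in the three-component step. Ring C is oxidised before the catechol is freed.
Stereochemistry: the target has no stereocentre and the C1=Cα geometry is locked by ring D. Cα of the leuco lactone arises racemic and becomes trigonal in the dehydrogenation.

Key step: step 8

Assumption: the target is taken as the drawn tautomer. A proton shift between the C4 oxygen and the oxygen of the 4-hydroxyphenyl group gives the fuchsone-type tautomer. This shift is assumed to be fast, so both drawings describe one substance.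

Step 1
Reactants: 1 2-bromoresorcinol
Product: 2 1,3-bis(benzyloxy)-2-bromobenzene
Conditions: BnBr (2.3 equiv), K2CO3, DMF, 60 °C
Reagents that add atoms: benzyl bromide, BrCc1ccccc1
Why: Williamson ether synthesis on both phenols, with benzyl chosen because it can later be removed by hydrogenolysis without touching the methyl ethers of ring A.

Step 2
Reactants: 2 1,3-bis(benzyloxy)-2-bromobenzene; 3 phenylboronic acid
Product: 4 2,6-bis(benzyloxy)biphenyl
Conditions: Pd(OAc)2 (2 mol %), SPhos (4 mol %), K3PO4, toluene/H2O, 100 °C
Reagents that add atoms: none
Why: Suzuki-Miyaura coupling, in which the bulky electron-rich biarylphosphine is suited to an aryl bromide flanked by two ortho alkoxy groups.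

Step 3
Reactants: 4 2,6-bis(benzyloxy)biphenyl
Product: 5 2,6-bis(benzyloxy)-3-iodobiphenyl
Conditions: NIS (1.0 equiv), TFA (cat.), MeCN, 0 °C to rt
Reagents that add atoms: N-iodosuccinimide, O=C1CCC(=O)N1I
Why: Electrophilic aromatic iodination, in which the two symmetry-equivalent carbons ortho to one benzyloxy group and para to the other are the only strongly activated sites, so one equivalent of NIS should stop at the mono-iodide.

Step 4
Reactants: 6 3,4-dimethoxyphenol
Product: 7 2-bromo-4,5-dimethoxyphenol
Conditions: NBS (1.0 equiv), CH2Cl2, 0 °C
Reagents that add atoms: N-bromosuccinimide, O=C1CCC(=O)N1Br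
Why: Electrophilic aromatic bromination at the carbon ortho to the hydroxyl and para to the 3-methoxy group, the most activated and least crowded position of this trioxygenated ring.

Step 5
Reactants: 5 2,6-bis(benzyloxy)-3-iodobiphenyl; 7 2-bromo-4,5-dimethoxyphenol
Product: 8 2,6-bis(benzyloxy)-3-(2-bromo-4,5-dimethoxyphenoxy)biphenyl
Conditions: CuI (10 mol %), picolinic acid (20 mol %), K3PO4, DMSO, 85 °C, Ar
Reagents that add atoms: none
Why: Ligand-accelerated Ullmann diaryl ether synthesis, in which the C-I bond of 5 engages copper much faster than the electron-rich C-Br bond next to the phenoxide oxygen, so the bromide should be carried through.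

Step 6
Reactants: 8 2,6-bis(benzyloxy)-3-(2-bromo-4,5-dimethoxyphenoxy)biphenyl
Product: 9 2,4-bis(benzyloxy)-7,8-dimethoxy-3-phenyldibenzofuran
Conditions: Pd(OAc)2 (5 mol %), PCy3·HBF4 (10 mol %), PivOH (30 mol %), K2CO3, DMA, 120 °C
Reagents that add atoms: none
Why: Intramolecular direct arylation by concerted metalation-deprotonation, in which insertion of zerovalent palladium into the C-Br bond fixes the ring A terminus and the only C-H ortho to the ether oxygen on ring C is the one within reach, so ring B should close with a single regiochemistry.

Step 7
Reactants: 9 2,4-bis(benzyloxy)-7,8-dimethoxy-3-phenyldibenzofuran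
Product: 10 7,8-dimethoxy-3-phenyldibenzofuran-2,4-diol
Conditions: H2 (1 atm), Pd/C (10 wt %), EtOAc/EtOH, rt
Reagents that add atoms: none
Why: Hydrogenolysis of aryl benzyl ethers, which leaves the methyl ethers and the dibenzofuran core untouched and frees the two meta-related hydroxyls that activate C1.

Step 8
Reactants: 10 7,8-dimethoxy-3-phenyldibenzofuran-2,4-diol; 11 glyoxylic acid (used as the monohydrate); 12 phenol
Product: 16 racemic leuco lactone dimethyl ether (C2-O lactone of 2-(2,4-dihydroxy-7,8-dimethoxy-3-phenyldibenzofuran-1-yl)-2-(4-hydroxyphenyl)acetic acid), via mandelic acid 13 (not isolated), via 3-hydroxylactone 14 (not isolated), via para-quinone methide 15 (not isolated)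
Conditions: 11 (1.5 equiv), AcOH, 50 °C, Ar; then 12 (10 equiv), MeSO3H (2 equiv), 70 °C, one pot
Reagents that add atoms: none
Why: In AcOH the aldehyde of 11 is attacked by C1 of 10 (Friedel-Crafts hydroxyalkylation) to give mandelic acid 13, and the C2 hydroxyl then adds to the carboxyl carbon (5-exo-trig lactonisation) and closes ring D as 3-hydroxylactone 14. MeSO3H, added only together with a large excess of 12, ionises the Cα-OH bond with the push of the C4 hydroxyl para to C1, giving para-quinone methide 15 or its protonated form, which alkylates phenol at its open para carbon and lets ring C become aromatic again. The closest known reaction type is the acid-mediated one-pot union of a phenol, glyoxylic acid and an arene to 3-arylbenzofuran-2(3H)-ones. Cα is the only new stereocentre, nothing controls it and a racemate is expected, which is of no consequence because step 9 flattens it. The aldehyde must choose C1 over ring A and over phenol: C1 is the 5-position of a 1,2,4-trioxygenated benzene with one free hydroxyl ortho and another para, whereas C6 and C9 of ring A lack a para donor, phenol is absent in the first stage, and only the C2 hydroxyl can reach the acid. Capture of 15 by a second molecule of 10 is held back by consuming 10 with excess 11 before strong acid is added, by the crowding of its bay carbon C1 and by the excess of phenol, while the bulk around Cα favours the para over the ortho carbon of phenol.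

Step 9
Reactants: 16 racemic leuco lactone dimethyl ether
Product: 17 quinone methide dimethyl ether (the target skeleton with C4=O and C1=Cα, with methoxy groups on C7 and C8)
Conditions: DDQ (1.05 equiv), 1,4-dioxane, rt
Reagents that add atoms: none
Why: DDQ dehydrogenation of a 4-hydroxybenzylic C-H to a para-quinone methide, the reaction type that turns 4-hydroxydiarylmethanes into fuchsones and leuco benzodifuranones into their dyes, in which hydride leaves from the doubly benzylic lactone Cα-H, the C4 hydroxyl gives up its proton and the racemic centre disappears.

Step 10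
Reactants: 17 quinone methide dimethyl ether
Product: 18 CNP0139113.0 (target)
Conditions: BBr3 (8 equiv), CH2Cl2, -78 °C to rt; then ice/H2O
Reagents that add atoms: none
Why: BBr3 cleavage of aryl methyl ethers, during which the enol lactone and the quinone methide carbonyl are expected only to bind boron reversibly, as quinones, aurones and coumestan lactones do under these conditions, and to be released on aqueous work-up.

Compound list
1 | 2-bromoresorcinol | Oc1cccc(O)c1Br | starting material
2 | 1,3-bis(benzyloxy)-2-bromobenzene | Brc1c(OCc2ccccc2)cccc1OCc1ccccc1 | intermediate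
3 | phenylboronic acid | OB(O)c1ccccc1 | starting material
4 | 2,6-bis(benzyloxy)biphenyl | C(Oc1cccc(OCc2ccccc2)c1-c1ccccc1)c1ccccc1 | intermediate
5 | 2,6-bis(benzyloxy)-3-iodobiphenyl | Ic1ccc(OCc2ccccc2)c(-c2ccccc2)c1OCc1ccccc1 | intermediate
6 | 3,4-dimethoxyphenol | COc1ccc(O)cc1OC | starting material
7 | 2-bromo-4,5-dimethoxyphenol | COc1cc(O)c(Br)cc1OC | intermediate
8 | 2,6-bis(benzyloxy)-3-(2-bromo-4,5-dimethoxyphenoxy)biphenyl | COc1cc(Br)c(Oc2ccc(OCc3ccccc3)c(-c3ccccc3)c2OCc2ccccc2)cc1OC | intermediate
9 | 2,4-bis(benzyloxy)-7,8-dimethoxy-3-phenyldibenzofuran | COc1cc2oc3c(OCc4ccccc4)c(-c4ccccc4)c(OCc4ccccc4)cc3c2cc1OC | intermediate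
10 | 7,8-dimethoxy-3-phenyldibenzofuran-2,4-diol | Oc1cc2c(oc3cc(OC)c(OC)cc23)c(O)c1-c1ccccc1 | intermediate
11 | glyoxylic acid (used as the monohydrate) | O=CC(=O)O | starting material
12 | phenol | Oc1ccccc1 | starting material
13 | 2-(2,4-dihydroxy-7,8-dimethoxy-3-phenyldibenzofuran-1-yl)-2-hydroxyacetic acid (racemic, not isolated) | COc1cc2oc3c(O)c(-c4ccccc4)c(O)c(C(O)C(=O)O)c3c2cc1OC | intermediate
14 | C2-O lactone of 13, a 3-hydroxybenzofuran-2(3H)-one fused on C1-C2 of the dibenzofuran (racemic, not isolated) | O=C1Oc2c(-c3ccccc3)c(O)c3oc4cc(OC)c(OC)cc4c3c2C1O | intermediate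
15 | para-quinone methide from 14 by loss of water, with C4=O and C1=CαH (not isolated) | O=C1OC2=C(c3ccccc3)C(=O)c3oc4cc(OC)c(OC)cc4c3C2=C1 | intermediate
16 | leuco lactone dimethyl ether, C2-O lactone of 2-(2,4-dihydroxy-7,8-dimethoxy-3-phenyldibenzofuran-1-yl)-2-(4-hydroxyphenyl)acetic acid (racemic at Cα) | O=C1Oc2c(-c3ccccc3)c(O)c3oc4cc(OC)c(OC)cc4c3c2C1c1ccc(O)cc1 | intermediate
17 | quinone methide dimethyl ether, 7,8-di-O-methyl ether of the target | O=C1OC2=C(c3ccccc3)C(=O)c3oc4cc(OC)c(OC)cc4c3C2=C1c1ccc(O)cc1 | intermediate
18 | CNP0139113.0 | O=C1OC2=C(c3ccccc3)C(=O)c3oc4cc(O)c(O)cc4c3C2=C1c1ccc(O)cc1 | target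

Total step count: 10. Longest linear sequence: 9 steps (steps 1, 2, 3, 5, 6, 7, 8, 9 and 10, from 2-bromoresorcinol). Step 4 lies on the side branch.

Steps most likely to fail

Step 8. Several things could erode the three-component union.
- Attack at the bay carbon C1 may be slow.
- Some cation may be captured by unreacted diol.
- Phenol may be alkylated at its ortho carbon.
- Phenol may consume the surplus glyoxylic acid.

The fallback sets out from 10 and buys the Cα-aryl bond instead of making it. Compound 10 is condensed with commercial racemic 4-hydroxymandelic acid (OC(C(=O)O)c1ccc(O)cc1) under MeSO3H in AcOH at 70 °C. This is the known two-component synthesis of 3-arylbenzofuranones from a phenol and a mandelic acid. The cation now forms on the hydroxyphenyl side and 10 acts only as the nucleophile. C1-Cα formation and lactonisation onto the C2 oxygen then lead back to the route at 16. No compound outside the list is made on this detour (F0).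

Step 10. The Lewis acid and bromide may add to the electrophilic quinone methide or open the enol lactone. Demethylation may also stall because ring A is conjugated with the boron-complexed chromophore. The fallback sets out from 16 and reverses the order of the last two operations. BBr3 in CH2Cl2 is applied to the robust aromatic leuco lactone and should give the racemic leuco lactone with free catechol F5. This is then dehydrogenated with exactly one equivalent of DDQ in dioxane. Any oxidation that begins at the catechol is expected to be passed on to the more stabilised extended quinone methide. The route is rejoined at 18.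

Step 5. Two ortho-substituted, electron-rich partners may couple sluggishly. Discrimination between iodide and bromide may be lost, leading to oligomerisation, and hydrodeiodination may compete. The fallback sets out from 4 and reverses the roles of the partners.
- Vilsmeier-Haack formylation (POCl3, DMF) should give 2,4-bis(benzyloxy)-3-phenylbenzaldehyde F1.
- Baeyer-Villiger oxidation with mCPBA should give 2,4-bis(benzyloxy)-3-phenylphenyl formate F2.
- K2CO3 in MeOH should give 2,4-bis(benzyloxy)-3-phenylphenol F3.
- Ullmann coupling of this phenol with commercial 4-bromoveratrole (COc1ccc(Br)cc1OC), using CuI, picolinic acid and K3PO4 in DMSO, should give 2,6-bis(benzyloxy)-3-(3,4-dimethoxyphenoxy)biphenyl F4. The bromide carries one halogen only and no ortho substituent.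
- Oxidative double C-H coupling with Pd(OAc)2 in PivOH under air at 120 °C then closes ring B. Here divalent palladium is regenerated by oxygen. Closure should occur at the less hindered ring A carbon para to the 3-methoxy group.

This comes back to the route at 9.

Further compounds
F0 | step 8 | none | none
F1 | step 5 | 2,4-bis(benzyloxy)-3-phenylbenzaldehyde | O=Cc1ccc(OCc2ccccc2)c(-c2ccccc2)c1OCc1ccccc1
F2 | step 5 | 2,4-bis(benzyloxy)-3-phenylphenyl formate | O=COc1ccc(OCc2ccccc2)c(-c2ccccc2)c1OCc1ccccc1
F3 | step 5 | 2,4-bis(benzyloxy)-3-phenylphenol | Oc1ccc(OCc2ccccc2)c(-c2ccccc2)c1OCc1ccccc1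
F4 | step 5 | 2,6-bis(benzyloxy)-3-(3,4-dimethoxyphenoxy)biphenyl | COc1ccc(Oc2ccc(OCc3ccccc3)c(-c3ccccc3)c2OCc2ccccc2)cc1OC
F5 | step 10 | leuco lactone with free catechol (racemic at Cα) | O=C1Oc2c(-c3ccccc3)c(O)c3oc4cc(O)c(O)cc4c3c2C1c1ccc(O)cc1
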